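**Retrosynthetic overview**

- The pyranone (ring C) is opened last: C2 is removed from the isoflavone, leaving a 2-hydroxydeoxybenzoin that is re-closed with an amide acetal.
- The strategy rests on ring A: oxygen on C7 and on C8a, the prenyl group on C8 between them, and the acyl carbon (C4) on C4a. This is the pattern a 2-prenyl-1,1,3-trioxygenated butadiene delivers to an acyl alkyne.
- Key disconnection: C5–C6 and C4a–C8a, giving a bis(silyloxy) methoxy diene and a terminal ynone (Diels–Alder reaction, then aromatisation).
- The diene comes from methyl acetoacetate and prenyl bromide. The ynone comes from 2,4,5-trimethoxybenzaldehyde by one-carbon homologation, ethynylation and oxidation.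
- Ring order: the trimethoxyphenyl ring is bought, ring A is built by cycloaddition, ring C is closed last.

Key step: step 9

Assumption: enol ethers 2 and 11 are carried on as E/Z mixtures and compounds 5 and 9 as racemates, because these stereo-elements are destroyed in later steps; the target has no stereocentre.

**Route**

Step 1
Reactants: 1 2,4,5-trimethoxybenzaldehyde
Product: 2 1,2,4-trimethoxy-5-(2-methoxyethenyl)benzene (E/Z mixture)
Conditions: Ph3P(CH2OMe)Cl, KOtBu, THF, 0 °C → rt
Reagents that add atoms: (methoxymethyl)triphenylphosphonium chloride, COC[P+](c1ccccc1)(c1ccccc1)c1ccccc1.[Cl-]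
Why: Wittig olefination with the methoxymethylene ylide is the standard one-carbon homologation of an aryl aldehyde and tolerates the electron-rich ring.

Step 2
Reactants: 2 1,2,4-trimethoxy-5-(2-methoxyethenyl)benzene
Product: 3 2-(2,4,5-trimethoxyphenyl)acetaldehyde
Conditions: 2 M aq. HCl, THF, 50 °C, N2; used crude at once
Reagents that add atoms: water, O
Why: Acid-catalysed enol ether hydrolysis (protonation at the benzylic carbon, then collapse of the hemiacetal) should unmask the arylacetaldehyde.

Step 3
Reactants: 3 2-(2,4,5-trimethoxyphenyl)acetaldehyde; 4 ethynylmagnesium bromide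
Product: 5 1-(2,4,5-trimethoxyphenyl)but-3-yn-2-ol (racemic)
Conditions: HC≡CMgBr (2 equiv, THF solution), THF, −78 → 0 °C; sat. aq. NH4Cl
Reagents that add atoms: none
Why: Grignard 1,2-addition of the alkynyl reagent at low temperature should outrun enolisation of the aldehyde; the carbinol centre forms without control and is removed in step 4.

Step 4
Reactants: 5 1-(2,4,5-trimethoxyphenyl)but-3-yn-2-ol
Product: 6 1-(2,4,5-trimethoxyphenyl)but-3-yn-2-one
Conditions: Dess–Martin periodinane, CH2Cl2, 0 °C → rt; aq. Na2S2O3/NaHCO3 work-up; used without storage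
Reagents that add atoms: none
Why: Dess–Martin oxidation converts propargylic alcohols to ynones under nearly neutral, non-aqueous conditions that spare the enolisable benzylic CH2 and the terminal alkyne.

Step 5
Reactants: 7 methyl acetoacetate; 8 prenyl bromide (1-bromo-3-methylbut-2-ene)
Product: 9 methyl 2-acetyl-5-methylhex-4-enoate (racemic)
Conditions: NaH (1.0 equiv), THF, 0 °C; then 8 (0.9 equiv), 0 °C → rt
Reagents that add atoms: none
Why: C-alkylation of the acetoacetate sodium enolate with a primary allylic bromide (SN2) is reliable, and keeping 7 in slight excess limits dialkylation.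

Step 6
Reactants: 9 methyl 2-acetyl-5-methylhex-4-enoate
Product: 11 methyl 3-methoxy-2-(3-methylbut-2-enyl)but-2-enoate (E/Z mixture), via dimethyl ketal 10 (not isolated)
Conditions: HC(OMe)3, MeOH, cat. TsOH·H2O, rt; then slow distillation of MeOH and HCO2Me (bath 100 °C); Et3N quench
Reagents that add atoms: trimethyl orthoformate, COC(OC)OC
Why: Acid-catalysed ketalisation with the orthoformate followed by loss of methanol gives the conjugated β-methoxy enoate (net O-methylation of the keto ester enol), under conditions to which the isolated trisubstituted alkene should be inert.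

Step 7
Reactants: 11 methyl 3-methoxy-2-(3-methylbut-2-enyl)but-2-enoate
Product: 12 3-methoxy-2-(3-methylbut-2-enyl)but-2-enoic acid
Conditions: KOH, MeOH/H2O, 60 °C; then 1 M HCl to pH 4 at 0 °C, Et2O extraction
Reagents that add atoms: potassium hydroxide, [K+].[OH-]
Why: Saponification leaves the base-stable enol ether untouched, and cold, barely acidic work-up should avoid its hydrolysis to the β-keto acid.

Step 8
Reactants: 12 3-methoxy-2-(3-methylbut-2-enyl)but-2-enoic acid
Product: 14 3-methoxy-2-(3-methylbut-2-enyl)-1,1-bis(trimethylsilyloxy)buta-1,3-diene, via dilithium dienediolate 13 (not isolated)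
Conditions: LiN(iPr)2 (2.2 equiv), THF, −78 → −40 °C; Me3SiCl (2.5 equiv), −78 °C → rt; pentane, filtration under Ar; used crude
Reagents that add atoms: chlorotrimethylsilane, C[Si](C)(C)Cl
Why: Double deprotonation (carboxyl proton, then the γ-methyl proton of the vinylogous system) gives dienediolate 13, whose two oxygen centres are silylated by Me3SiCl, the usual way to bis(trimethylsilyl) ketene acetals from carboxylic acid dianions.

Step 9
Reactants: 14 3-methoxy-2-(3-methylbut-2-enyl)-1,1-bis(trimethylsilyloxy)buta-1,3-diene; 6 1-(2,4,5-trimethoxyphenyl)but-3-yn-2-one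
Product: 17 1-[2-hydroxy-4-methoxy-3-(3-methylbut-2-enyl)phenyl]-2-(2,4,5-trimethoxyphenyl)ethanone, via cyclohexadiene cycloadduct 15 (not isolated), via aryl trimethylsilyl ether 16 (not isolated)
Conditions: 14 (1.5 equiv), toluene, 0 → 60 °C, Ar; then THF, 5% aq. citric acid, rt
Reagents that add atoms: none
Why: The electron-rich diene 14 and the electron-poor terminal ynone 6 undergo a normal-electron-demand Diels–Alder reaction (concerted but asynchronous, or stepwise as a Mukaiyama–Michael addition followed by 6-exo-trig attack of the allenolate carbon on the bis(silyloxy)carbenium carbon) to give 1,4-cyclohexadiene 15, which aromatises by 1,4-elimination of Me3SiOH to 16; the mild aqueous acid then cleaves the aryl silyl ether to the chelated phenol 17. The closest known reaction type is the cycloaddition–aromatisation of vinylketene acetals with acetylenic ketones and esters, which gives acyl resorcinol derivatives. Ring A is the only ring closed, in a (4+2) mode, forming C5–C6 (diene CH2 to the ynone β-carbon) and C4a–C8a (ketene acetal carbon to the ynone α-carbon). No stereocentre is created, since the ketal carbon of 15 carries two identical silyloxy groups and becomes aromatic. The step needs this single regiochemistry and attack on the alkyne rather than the carbonyl: the three oxygen donors put the largest HOMO coefficient on the unsubstituted CH2 terminus, which meets the largest LUMO coefficient at the ynone β-carbon, and the absence of a Lewis acid keeps the ketone and the enolisable CH2 of 6 out of play. Because both oxygens on the future C8a carry the same silyl group, only Me3SiOH can leave, so the phenol needed for O1 is delivered unambiguously and the prenyl group arrives fixed on C8 between the two oxygens.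

Step 10
Reactants: 17 1-[2-hydroxy-4-methoxy-3-(3-methylbut-2-enyl)phenyl]-2-(2,4,5-trimethoxyphenyl)ethanone
Product: 19 prebarbigerone, 7-methoxy-8-(3-methylbut-2-enyl)-3-(2,4,5-trimethoxyphenyl)chromen-4-one, via enaminone 18 (not isolated)
Conditions: Me2NCH(OMe)2 (3 equiv), toluene, 90 °C
Reagents that add atoms: N,N-dimethylformamide dimethyl acetal, COC(OC)N(C)C
Why: Condensation of the active methylene with the amide acetal gives enaminone 18, whose phenol adds to the β-carbon (6-endo-trig) and expels dimethylamine, the standard deoxybenzoin-to-isoflavone annulation, run without acid so the prenyl group is not at risk.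

**Compound list**

1 | 2,4,5-trimethoxybenzaldehyde | COc1cc(OC)c(C=O)cc1OC | starting material
2 | 1,2,4-trimethoxy-5-(2-methoxyethenyl)benzene (E/Z mixture) | COC=Cc1cc(OC)c(OC)cc1OC | intermediate
3 | 2-(2,4,5-trimethoxyphenyl)acetaldehyde | O=CCc1cc(OC)c(OC)cc1OC | intermediate
4 | ethynylmagnesium bromide | C#C[Mg]Br | starting material
5 | 1-(2,4,5-trimethoxyphenyl)but-3-yn-2-ol (racemic) | C#CC(O)Cc1cc(OC)c(OC)cc1OC | intermediate
6 | 1-(2,4,5-trimethoxyphenyl)but-3-yn-2-one | C#CC(=O)Cc1cc(OC)c(OC)cc1OC | intermediate
7 | methyl acetoacetate | CC(=O)CC(=O)OC | starting material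
8 | prenyl bromide (1-bromo-3-methylbut-2-ene) | CC(C)=CCBr | starting material
9 | methyl 2-acetyl-5-methylhex-4-enoate (racemic) | COC(=O)C(CC=C(C)C)C(C)=O | intermediate
10 | methyl 3,3-dimethoxy-2-(3-methylbut-2-enyl)butanoate (not isolated) | COC(=O)C(CC=C(C)C)C(C)(OC)OC | intermediate
11 | methyl 3-methoxy-2-(3-methylbut-2-enyl)but-2-enoate (E/Z mixture) | COC(C)=C(CC=C(C)C)C(=O)OC | intermediate
12 | 3-methoxy-2-(3-methylbut-2-enyl)but-2-enoic acid | COC(C)=C(CC=C(C)C)C(=O)O | intermediate
13 | dilithium 3-methoxy-2-(3-methylbut-2-enyl)buta-1,3-diene-1,1-diolate (not isolated) | [Li+].[Li+].C=C(OC)C(CC=C(C)C)=C([O-])[O-] | intermediate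
14 | 3-methoxy-2-(3-methylbut-2-enyl)-1,1-bis(trimethylsilyloxy)buta-1,3-diene | C=C(OC)C(CC=C(C)C)=C(O[Si](C)(C)C)O[Si](C)(C)C | intermediate
15 | 1-[4-methoxy-5-(3-methylbut-2-enyl)-6,6-bis(trimethylsilyloxy)cyclohexa-1,4-dien-1-yl]-2-(2,4,5-trimethoxyphenyl)ethanone (not isolated) | COC1=C(CC=C(C)C)C(O[Si](C)(C)C)(O[Si](C)(C)C)C(C(=O)Cc2cc(OC)c(OC)cc2OC)=CC1 | intermediate
16 | 1-[4-methoxy-3-(3-methylbut-2-enyl)-2-(trimethylsilyloxy)phenyl]-2-(2,4,5-trimethoxyphenyl)ethanone (not isolated) | COc1ccc(C(=O)Cc2cc(OC)c(OC)cc2OC)c(O[Si](C)(C)C)c1CC=C(C)C | intermediate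
17 | 1-[2-hydroxy-4-methoxy-3-(3-methylbut-2-enyl)phenyl]-2-(2,4,5-trimethoxyphenyl)ethanone | COc1ccc(C(=O)Cc2cc(OC)c(OC)cc2OC)c(O)c1CC=C(C)C | intermediate
18 | 3-(dimethylamino)-1-[2-hydroxy-4-methoxy-3-(3-methylbut-2-enyl)phenyl]-2-(2,4,5-trimethoxyphenyl)prop-2-en-1-one (not isolated) | COc1ccc(C(=O)C(=CN(C)C)c2cc(OC)c(OC)cc2OC)c(O)c1CC=C(C)C | intermediate
19 | prebarbigerone, 7-methoxy-8-(3-methylbut-2-enyl)-3-(2,4,5-trimethoxyphenyl)chromen-4-one | COc1cc(OC)c(-c2coc3c(CC=C(C)C)c(OC)ccc3c2=O)cc1OC | target

**Count**

Total steps: 10. Longest linear sequence: 6 steps (steps 1–4, 9, 10 or steps 5–8, 9, 10).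

**Steps most likely to fail**

1. Step 9. The cycloaddition may be outrun by oligomerisation of the ynone, by 1,2-addition of the diene to the ketone, or by silyl transfer after the first C–C bond so that the ring never closes. The fallback builds the same deoxybenzoin on a preformed arene; it sets out from aldehyde 3 and returns at 17. Pinnick oxidation (NaClO2, NaH2PO4, 2-methylbut-2-ene, tBuOH/H2O) would give 2-(2,4,5-trimethoxyphenyl)acetic acid F1. Acylation of resorcinol with F1 in BF3·OEt2 at 80 °C would give 1-(2,4-dihydroxyphenyl)-2-(2,4,5-trimethoxyphenyl)ethanone F2. The non-chelated 4-hydroxyl would be etherified with 3-chloro-3-methylbut-1-yne (K2CO3, KI, cat. CuI, acetone) to 1-[2-hydroxy-4-(2-methylbut-3-yn-2-yloxy)phenyl]-2-(2,4,5-trimethoxyphenyl)ethanone F3. Semi-hydrogenation (H2, Pd on CaCO3 poisoned with Pb(OAc)2, quinoline) would give 1-[2-hydroxy-4-(2-methylbut-3-en-2-yloxy)phenyl]-2-(2,4,5-trimethoxyphenyl)ethanone F4. Aromatic Claisen rearrangement (N,N-diethylaniline, 150 °C), directed to the position between the two oxygens by the chelate-fixed bond, would give 1-[2,4-dihydroxy-3-(3-methylbut-2-enyl)phenyl]-2-(2,4,5-trimethoxyphenyl)ethanone F5. Mono-methylation of the free 4-hydroxyl (MeI, K2CO3, acetone) should then give 17.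

2. Step 8. The second deprotonation of the carboxylate may be incomplete or misdirected, the dienediolate may lose methoxide on warming, silylation may occur on carbon, or the ketene acetal may hydrolyse on isolation. The fallback uses the ester enolate instead of the acid dianion; it sets out from ester 11 and returns at 17. Treatment of 11 with LiN(iPr)2 and Me3SiCl in THF at −78 °C would give the mixed ketene acetal [1,3-dimethoxy-2-(3-methylbut-2-enyl)buta-1,3-dienoxy]trimethylsilane F6. Cycloaddition of F6 with ynone 6 in toluene would give 1-[4,6-dimethoxy-5-(3-methylbut-2-enyl)-6-(trimethylsilyloxy)cyclohexa-1,4-dien-1-yl]-2-(2,4,5-trimethoxyphenyl)ethanone F7. Buffered fluoride (KF, AcOH, MeOH, 0 °C) would cleave the Si–O bond; the hemiketal should expel methanol and the dienone tautomerise to 17. Fluoride is used because acid-induced ionisation could instead expel the silanol and leave a methyl ether at that position.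

3. Step 4. The terminal ynone, with its acidic benzylic CH2, may enolise and oligomerise during oxidation, work-up or concentration. The fallback masks the alkyne terminus; it sets out from aldehyde 3 and returns at 6. Addition of LiC≡CSiMe3 (trimethylsilylacetylene, n-BuLi, THF, −78 °C) would give 1-(2,4,5-trimethoxyphenyl)-4-(trimethylsilyl)but-3-yn-2-ol F8. Dess–Martin oxidation would give 1-(2,4,5-trimethoxyphenyl)-4-(trimethylsilyl)but-3-yn-2-one F9, which should tolerate chromatography and storage. The C–Si bond would be cleaved with cat. Na2B4O7 in MeOH at rt immediately before step 9, releasing 6.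

**Further compounds**

F1 | step 9 | 2-(2,4,5-trimethoxyphenyl)acetic acid | OC(=O)Cc1cc(OC)c(OC)cc1OC
F2 | step 9 | 1-(2,4-dihydroxyphenyl)-2-(2,4,5-trimethoxyphenyl)ethanone | O=C(Cc1cc(OC)c(OC)cc1OC)c1ccc(O)cc1O
F3 | step 9 | 1-[2-hydroxy-4-(2-methylbut-3-yn-2-yloxy)phenyl]-2-(2,4,5-trimethoxyphenyl)ethanone | C#CC(C)(C)Oc1ccc(C(=O)Cc2cc(OC)c(OC)cc2OC)c(O)c1
F4 | step 9 | 1-[2-hydroxy-4-(2-methylbut-3-en-2-yloxy)phenyl]-2-(2,4,5-trimethoxyphenyl)ethanone | C=CC(C)(C)Oc1ccc(C(=O)Cc2cc(OC)c(OC)cc2OC)c(O)c1
F5 | step 9 | 1-[2,4-dihydroxy-3-(3-methylbut-2-enyl)phenyl]-2-(2,4,5-trimethoxyphenyl)ethanone | CC(C)=CCc1c(O)ccc(C(=O)Cc2cc(OC)c(OC)cc2OC)c1O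
F6 | step 8 | [1,3-dimethoxy-2-(3-methylbut-2-enyl)buta-1,3-dienoxy]trimethylsilane | C=C(OC)C(CC=C(C)C)=C(OC)O[Si](C)(C)C
F7 | step 8 | 1-[4,6-dimethoxy-5-(3-methylbut-2-enyl)-6-(trimethylsilyloxy)cyclohexa-1,4-dien-1-yl]-2-(2,4,5-trimethoxyphenyl)ethanone | COC1=C(CC=C(C)C)C(OC)(O[Si](C)(C)C)C(C(=O)Cc2cc(OC)c(OC)cc2OC)=CC1
F8 | step 4 | 1-(2,4,5-trimethoxyphenyl)-4-(trimethylsilyl)but-3-yn-2-ol | C[Si](C)(C)C#CC(O)Cc1cc(OC)c(OC)cc1OC
F9 | step 4 | 1-(2,4,5-trimethoxyphenyl)-4-(trimethylsilyl)but-3-yn-2-one | C[Si](C)(C)C#CC(=O)Cc1cc(OC)c(OC)cc1OC
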